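**Retrosynthetic overview**
1. The target comes from a protected 9‑epi‑drimenyl arene carrying three SEM ethers and one TIPS ether; the TIPS oxygen is the one that is sulfated, and the SEM groups are removed last with fluoride.
2. The C8 methyl/Δ7 alkene comes from an enol triflate of a 9‑arylmethyl Δ6‑en‑8‑one. The C9–CH2Ar bond is made by alkylating the kinetic dienolate of a C13 bicyclic enone with a tetra‑oxygenated benzyl bromide, anti to the angular methyl (sets C9).
3. The bicyclic enone comes from a trans‑decal‑6‑one by Wharton 1,3‑carbonyl transposition. The decalone comes from acid‑initiated ring‑A closure of an enol acetate made by copper‑catalysed asymmetric conjugate addition to 3‑methylcyclohexenone (sets C10; C5 by equilibration).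
4. The benzyl bromide comes from directed ortho‑lithiation/hydroxymethylation of a tris‑SEM, mono‑TIPS tetraoxybenzene, itself from bromination/oxidation of tris‑SEM hydroxyquinol and Thiele–Winter acetoxylation of 1,4‑benzoquinone.
5. Ring order: ring B is the purchased cyclohexenone, ring A is closed onto it, and the preformed arene is attached last.

Assumption: the target is made exactly as drawn, (5S,9R,10S) in drimane numbering (arylmethyl at C9 trans to the angular methyl), as the free hydrogen sulfate; SEM = 2‑(trimethylsilyl)ethoxymethyl, TIPS = triisopropylsilyl.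

**Branch A: bicyclic enone**

Step 1
Reactants: 1 5‑bromo‑2‑methylpent‑2‑ene; 2 3‑methylcyclohex‑2‑en‑1‑one
Product: 5 (S)‑3‑methyl‑3‑(4‑methylpent‑3‑en‑1‑yl)cyclohex‑1‑en‑1‑yl acetate, via Grignard reagent 3 (not isolated), via magnesium enolate 4 (not isolated)
Conditions: Mg, Et2O, rt; then 2, Cu(OTf)2 (3 mol%), chiral hydroxyalkyl imidazolinium salt (NHC precursor, 4 mol%), Et2O, 0 °C; then Ac2O, 0 °C → rt
Reagents that add atoms: acetic anhydride, CC(=O)OC(C)=O
Why: Copper‑catalysed asymmetric conjugate addition of the Grignard reagent to the β,β‑disubstituted enone sets the quaternary centre (future C10) as S through the chiral NHC–copper catalyst (ligand antipode chosen accordingly; any minor enantiomer is removed later by recrystallisation of a ketone intermediate), and O‑acetylation of the magnesium enolate fixes the enol double bond toward the quaternary carbon.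

Step 2
Reactants: 5 (S)‑3‑methyl‑3‑(4‑methylpent‑3‑en‑1‑yl)cyclohex‑1‑en‑1‑yl acetate
Product: 6 (4aR,8aS)‑4a,8,8‑trimethyloctahydronaphthalen‑1(2H)‑one (trans‑fused)
Conditions: ClSO3H (2 equiv), 2‑nitropropane, −78 °C; H2O quench; then NaOMe (cat.), MeOH, rt
Reagents that add atoms: none
Why: Brønsted‑acid cation–olefin cyclisation, in which Markovnikov protonation of the trisubstituted alkene gives a tertiary cation that is trapped by the enol acetate carbon next to the quaternary centre to close ring A, the acetyl group is lost on quench, and base equilibration of the ring‑fusion CH next to the carbonyl gives the more stable trans‑decalone (8a‑H anti to the 4a‑methyl).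

Step 3
Reactants: 6 (4aR,8aS)‑4a,8,8‑trimethyloctahydronaphthalen‑1(2H)‑one
Product: 8 trimethyl{[(4aR,8aS)‑4a,8,8‑trimethyl‑3,4,4a,5,6,7,8,8a‑octahydronaphthalen‑1‑yl]oxy}silane, via lithium enolate 7 (not isolated)
Conditions: LiN(i‑Pr)2, THF, −78 °C; then Me3SiCl, −78 °C → 0 °C
Reagents that add atoms: chlorotrimethylsilane, C[Si](C)(C)Cl
Why: Kinetic deprotonation occurs at the unhindered CH2 and not at the ring‑fusion methine flanked by two quaternary carbons, and O‑silylation gives the Δ1,2 silyl enol ether without touching a stereocentre.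

Step 4
Reactants: 8 silyl enol ether
Product: 9 (4aR,8aS)‑4a,8,8‑trimethyl‑4a,5,6,7,8,8a‑hexahydronaphthalen‑1(4H)‑one
Conditions: Pd(OAc)2 (1.05 equiv), MeCN, rt
Reagents that add atoms: none
Why: Saegusa–Ito oxidation, in which the palladium enolate undergoes β‑hydride elimination to the enone and palladium metal.

Step 5
Reactants: 9 enone
Product: 10 (4aR,8aS)‑2,3‑epoxy‑4a,8,8‑trimethyloctahydronaphthalen‑1(2H)‑one with the epoxide oxygen anti to the 4a‑methyl
Conditions: 30% H2O2, NaOH (cat.), MeOH, 0 °C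
Reagents that add atoms: hydrogen peroxide, OO
Why: Weitz–Scheffer nucleophilic epoxidation, with hydroperoxide adding to the β‑carbon on the face away from the axial angular methyl (both epoxide centres are erased in the next two steps).

Step 6
Reactants: 10 epoxy ketone
Product: 12 (2S,4aS,8aR)‑5,5,8a‑trimethyl‑1,2,4a,5,6,7,8,8a‑octahydronaphthalen‑2‑ol, via epoxy hydrazone 11 (not isolated)
Conditions: N2H4·H2O (3 equiv), AcOH (cat.), MeOH, 0 °C → rt
Reagents that add atoms: none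
Why: Wharton transposition, in which the epoxy hydrazone fragments with loss of N2 so that the former carbonyl carbon becomes an alkene carbon and the oxygen ends up on the former β‑carbon with its epoxide configuration retained.

Step 7
Reactants: 12 allylic alcohol
Product: 13 (4aS,8aR)‑5,5,8a‑trimethyl‑4a,5,6,7,8,8a‑hexahydronaphthalen‑2(1H)‑one
Conditions: MnO2 (activated, excess), CH2Cl2, rt
Reagents that add atoms: none
Why: Selective MnO2 oxidation of the allylic alcohol gives the enone whose only CH2 next to the carbonyl is the one beside the quaternary carbon (future C9).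

**Branch B: benzyl bromide**

Step 8
Reactants: 14 1,4‑benzoquinone
Product: 15 benzene‑1,2,4‑triyl triacetate
Conditions: Ac2O, H2SO4 (cat.), 40 °C
Reagents that add atoms: acetic anhydride, CC(=O)OC(C)=O
Why: Thiele–Winter acetoxylation (conjugate addition of acetate to the protonated quinone, enolisation and acetylation).

Step 9
Reactants: 15 benzene‑1,2,4‑triyl triacetate
Product: 16 benzene‑1,2,4‑triol
Conditions: HCl (cat.), MeOH, reflux, Ar
Reagents that add atoms: none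
Why: Acid‑catalysed transesterification to methyl acetate frees the triol, which is kept under argon because it oxidises in air.

Step 10
Reactants: 16 benzene‑1,2,4‑triol
Product: 17 1,2,4‑tris(SEM‑oxy)benzene
Conditions: Me3SiCH2CH2OCH2Cl (3.6 equiv), i‑Pr2NEt, DMF, 0 °C → rt, Ar
Reagents that add atoms: 2‑(trimethylsilyl)ethoxymethyl chloride, C[Si](C)(C)CCOCCl
Why: O‑alkylation of the phenols by the reactive chloromethyl ether gives three acetal ethers that later direct lithiation and are removable with fluoride.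

Step 11
Reactants: 17 1,2,4‑tris(SEM‑oxy)benzene
Product: 18 1‑bromo‑2,4,5‑tris(SEM‑oxy)benzene
Conditions: NBS (1.0 equiv), MeCN, 0 °C
Reagents that add atoms: N‑bromosuccinimide, O=C1CCC(=O)N1Br
Why: Electrophilic aromatic bromination goes to the position para to one alkoxy group and ortho to another, not to the crowded site between two alkoxy groups.

Step 12
Reactants: 18 aryl bromide
Product: 21 2,4,5‑tris(SEM‑oxy)phenol, via aryllithium 19 (not isolated), via dimethyl arylboronate 20 (not isolated)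
Conditions: n‑BuLi, THF, −78 °C; B(OMe)3, −78 °C → 0 °C; 30% H2O2, aq. NaOH, 0 °C
Reagents that add atoms: hydrogen peroxide, OO
Why: Bromine–lithium exchange, borylation and oxidative C–B to C–O migration install the fourth oxygen as the only free phenol.

Step 13
Reactants: 21 2,4,5‑tris(SEM‑oxy)phenol
Product: 22 triisopropyl[2,4,5‑tris(SEM‑oxy)phenoxy]silane
Conditions: i‑Pr3SiCl, imidazole, DMF, rt
Reagents that add atoms: chlorotriisopropylsilane, CC(C)[Si](Cl)(C(C)C)C(C)C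
Why: Silylation marks the oxygen that will carry the sulfate with a bulky, non‑coordinating group that is orthogonal to SEM.

Step 14
Reactants: 22 silyl ether
Product: 24 [2,3,6‑tris(SEM‑oxy)‑5‑(triisopropylsilyloxy)phenyl]methanol, via aryllithium 23 (not isolated)
Conditions: n‑BuLi, TMEDA, THF, −78 °C → 0 °C; (CH2O)n (dry paraformaldehyde), −78 °C → rt
Reagents that add atoms: formaldehyde (as paraformaldehyde), C=O
Why: Directed ortho‑metalation occurs at the CH flanked by two chelating SEM ethers (the other CH is shielded by the TIPS ether), and the aryllithium adds to formaldehyde to give the benzylic alcohol.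

Step 15
Reactants: 24 benzylic alcohol
Product: 25 [3‑(bromomethyl)‑2,4,5‑tris(SEM‑oxy)phenoxy]triisopropylsilane
Conditions: CBr4, PPh3, CH2Cl2, −20 °C → 0 °C; used at once
Reagents that add atoms: tetrabromomethane, BrC(Br)(Br)Br
Why: Appel reaction converts the primary benzylic alcohol to the bromide under neutral conditions that spare the acetal and silyl ethers.

**Fragment union and endgame**

Step 16
Reactants: 13 (4aS,8aR)‑5,5,8a‑trimethyl‑4a,5,6,7,8,8a‑hexahydronaphthalen‑2(1H)‑one; 25 benzyl bromide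
Product: 27 (1S,4aS,8aS)‑1‑{[2,3,6‑tris(SEM‑oxy)‑5‑(triisopropylsilyloxy)phenyl]methyl}‑5,5,8a‑trimethyl‑4a,5,6,7,8,8a‑hexahydronaphthalen‑2(1H)‑one, via lithium dienolate 26 (not isolated)
Conditions: LiN(i‑Pr)2 (1.05 equiv), THF, −78 °C; then 25 (1.1 equiv), DMPU, −78 °C → −30 °C
Reagents that add atoms: none
Why: Kinetic α′‑deprotonation gives the cross‑conjugated dienolate, and SN2 alkylation by the benzylic bromide takes place on the face anti to the axial angular methyl of the adjacent quaternary carbon, which sets C1 (drimane C9) with the arylmethyl group trans to that methyl.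

Step 17
Reactants: 27 benzylated enone
Product: 29 (1S,4aS,8aS)‑1‑{[2,3,6‑tris(SEM‑oxy)‑5‑(triisopropylsilyloxy)phenyl]methyl}‑5,5,8a‑trimethyl‑1,4,4a,5,6,7,8,8a‑octahydronaphthalen‑2‑yl trifluoromethanesulfonate, via lithium enolate 28 (not isolated)
Conditions: LiBH(s‑Bu)3, THF, −78 °C; then PhNTf2, −78 °C → 0 °C
Reagents that add atoms: N‑phenylbis(trifluoromethanesulfonimide), O=S(=O)(N(c1ccccc1)S(=O)(=O)C(F)(F)F)C(F)(F)F
Why: Conjugate hydride reduction of the β‑unsubstituted cyclohexenone gives the enolate only on the side away from C1, so triflation fixes the future Δ7 double bond and the new stereocentre is never enolised.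

Step 18
Reactants: 29 enol triflate
Product: 30 triisopropyl[2,4,5‑tris(SEM‑oxy)‑3‑{[(1R,4aS,8aS)‑2,5,5,8a‑tetramethyl‑1,4,4a,5,6,7,8,8a‑octahydronaphthalen‑1‑yl]methyl}phenoxy]silane
Conditions: MeMgBr, Fe(acac)3 (5 mol%), THF/NMP, −30 °C → 0 °C
Reagents that add atoms: methylmagnesium bromide, C[Mg]Br
Why: Iron‑catalysed Kumada‑type cross‑coupling replaces the alkenyl triflate by methyl with retention of the double‑bond position, completing the 9‑epi‑drimenyl skeleton (the descriptor at C1 changes to R only through priorities).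

Step 19
Reactants: 30 protected drimenyl arene
Product: 32 tetrabutylammonium 2,4,5‑tris(SEM‑oxy)‑3‑{[(1R,4aS,8aS)‑2,5,5,8a‑tetramethyl‑1,4,4a,5,6,7,8,8a‑octahydronaphthalen‑1‑yl]methyl}phenyl sulfate, via tetrabutylammonium phenoxide 31 (not isolated)
Conditions: Bu4NF (1.1 equiv), THF, 0 °C; then SO3·pyridine (4 equiv), pyridine, rt
Reagents that add atoms: tetrabutylammonium fluoride, CCCC[N+](CCCC)(CCCC)CCCC.[F-]; sulfur trioxide–pyridine complex, O=S(=O)([O-])[n+]1ccccc1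
Why: Fluoride cleaves the aryl silyl ether at 0 °C while the SEM acetals stay intact, and the liberated phenoxide is O‑sulfated by the sulfur trioxide complex, placing the sulfate on the one oxygen that was differentiated in step 13.

Step 20
Reactants: 32 protected aryl sulfate
Product: 34 2,4,5‑trihydroxy‑3‑{[(1R,4aS,8aS)‑2,5,5,8a‑tetramethyl‑1,4,4a,5,6,7,8,8a‑octahydronaphthalen‑1‑yl]methyl}phenyl hydrogen sulfate (target), via tetrabutylammonium sulfate salt 33 (not isolated)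
Conditions: Bu4NF (10 equiv), H2NCH2CH2NH2 (10 equiv), DMF, 45 °C, degassed, Ar; then Dowex 50W (H+ form), 0 °C, lyophilise
Reagents that add atoms: none
Why: Fluoride attack at silicon triggers β‑elimination and hemiacetal collapse of each SEM group under non‑acidic conditions that leave the sulfate monoester anion and the trisubstituted alkene untouched, ethylenediamine traps the formaldehyde, and proton exchange gives the free acid.

**Compound list**
1 | 5‑bromo‑2‑methylpent‑2‑ene | CC(C)=CCCBr | starting material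
2 | 3‑methylcyclohex‑2‑en‑1‑one | CC1=CC(=O)CCC1 | starting material
3 | (4‑methylpent‑3‑en‑1‑yl)magnesium bromide | CC(C)=CCC[Mg]Br | intermediate
4 | bromomagnesium (S)‑3‑methyl‑3‑(4‑methylpent‑3‑en‑1‑yl)cyclohex‑1‑en‑1‑olate | Br[Mg]OC1=C[C@](C)(CCC=C(C)C)CCC1 | intermediate
5 | (S)‑3‑methyl‑3‑(4‑methylpent‑3‑en‑1‑yl)cyclohex‑1‑en‑1‑yl acetate | CC(=O)OC1=C[C@](C)(CCC=C(C)C)CCC1 | intermediate
6 | (4aR,8aS)‑4a,8,8‑trimethyloctahydronaphthalen‑1(2H)‑one | O=C1CCC[C@@]2(C)CCCC(C)(C)[C@H]12 | intermediate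
7 | lithium enolate of 6 (C1=C2) | [Li]OC1=CCC[C@@]2(C)CCCC(C)(C)[C@H]12 | intermediate
8 | trimethyl{[(4aR,8aS)‑4a,8,8‑trimethyl‑3,4,4a,5,6,7,8,8a‑octahydronaphthalen‑1‑yl]oxy}silane | C[Si](C)(C)OC1=CCC[C@@]2(C)CCCC(C)(C)[C@H]12 | intermediate
9 | (4aR,8aS)‑4a,8,8‑trimethyl‑4a,5,6,7,8,8a‑hexahydronaphthalen‑1(4H)‑one | O=C1C=CC[C@@]2(C)CCCC(C)(C)[C@H]12 | intermediate
10 | (4aR,8aS)‑2,3‑epoxy‑4a,8,8‑trimethyloctahydronaphthalen‑1(2H)‑one, epoxide anti to the 4a‑methyl | O=C1[C@H]2O[C@H]2C[C@@]3(C)CCCC(C)(C)[C@H]13 | intermediate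
11 | hydrazone of 10 | NN=C1[C@H]2O[C@H]2C[C@@]3(C)CCCC(C)(C)[C@H]13 | intermediate
12 | (2S,4aS,8aR)‑5,5,8a‑trimethyl‑1,2,4a,5,6,7,8,8a‑octahydronaphthalen‑2‑ol | O[C@@H]1C=C[C@H]2C(C)(C)CCC[C@]2(C)C1 | intermediate
13 | (4aS,8aR)‑5,5,8a‑trimethyl‑4a,5,6,7,8,8a‑hexahydronaphthalen‑2(1H)‑one | O=C1C=C[C@H]2C(C)(C)CCC[C@]2(C)C1 | intermediate
14 | 1,4‑benzoquinone | O=C1C=CC(=O)C=C1 | starting material
15 | benzene‑1,2,4‑triyl triacetate | CC(=O)Oc1ccc(OC(C)=O)c(OC(C)=O)c1 | intermediate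
16 | benzene‑1,2,4‑triol | Oc1ccc(O)c(O)c1 | intermediate
17 | 1,2,4‑tris{[2‑(trimethylsilyl)ethoxy]methoxy}benzene | C[Si](C)(C)CCOCOc1ccc(OCOCC[Si](C)(C)C)c(OCOCC[Si](C)(C)C)c1 | intermediate
18 | 1‑bromo‑2,4,5‑tris(SEM‑oxy)benzene | Brc1cc(OCOCC[Si](C)(C)C)c(OCOCC[Si](C)(C)C)cc1OCOCC[Si](C)(C)C | intermediate
19 | [2,4,5‑tris(SEM‑oxy)phenyl]lithium | [Li]c1cc(OCOCC[Si](C)(C)C)c(OCOCC[Si](C)(C)C)cc1OCOCC[Si](C)(C)C | intermediate
20 | dimethyl [2,4,5‑tris(SEM‑oxy)phenyl]boronate | COB(OC)c1cc(OCOCC[Si](C)(C)C)c(OCOCC[Si](C)(C)C)cc1OCOCC[Si](C)(C)C | intermediate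
21 | 2,4,5‑tris(SEM‑oxy)phenol | Oc1cc(OCOCC[Si](C)(C)C)c(OCOCC[Si](C)(C)C)cc1OCOCC[Si](C)(C)C | intermediate
22 | triisopropyl[2,4,5‑tris(SEM‑oxy)phenoxy]silane | CC(C)[Si](Oc1cc(OCOCC[Si](C)(C)C)c(OCOCC[Si](C)(C)C)cc1OCOCC[Si](C)(C)C)(C(C)C)C(C)C | intermediate
23 | [2,3,6‑tris(SEM‑oxy)‑5‑(triisopropylsilyloxy)phenyl]lithium | [Li]c1c(OCOCC[Si](C)(C)C)c(OCOCC[Si](C)(C)C)cc(O[Si](C(C)C)(C(C)C)C(C)C)c1OCOCC[Si](C)(C)C | intermediate
24 | [2,3,6‑tris(SEM‑oxy)‑5‑(triisopropylsilyloxy)phenyl]methanol | OCc1c(OCOCC[Si](C)(C)C)c(OCOCC[Si](C)(C)C)cc(O[Si](C(C)C)(C(C)C)C(C)C)c1OCOCC[Si](C)(C)C | intermediate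
25 | [3‑(bromomethyl)‑2,4,5‑tris(SEM‑oxy)phenoxy]triisopropylsilane | BrCc1c(OCOCC[Si](C)(C)C)c(OCOCC[Si](C)(C)C)cc(O[Si](C(C)C)(C(C)C)C(C)C)c1OCOCC[Si](C)(C)C | intermediate
26 | lithium dienolate of 13 (C1=C2–OLi, C3=C4) | [Li]OC=1C=C[C@H]2C(C)(C)CCC[C@]2(C)C=1 | intermediate
27 | (1S,4aS,8aS)‑1‑{[2,3,6‑tris(SEM‑oxy)‑5‑(triisopropylsilyloxy)phenyl]methyl}‑5,5,8a‑trimethyl‑4a,5,6,7,8,8a‑hexahydronaphthalen‑2(1H)‑one | O=C1C=C[C@H]2C(C)(C)CCC[C@]2(C)[C@@H]1Cc1c(OCOCC[Si](C)(C)C)c(OCOCC[Si](C)(C)C)cc(O[Si](C(C)C)(C(C)C)C(C)C)c1OCOCC[Si](C)(C)C | intermediate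
28 | lithium enolate from 27 (C2=C3) | [Li]OC1=CC[C@H]2C(C)(C)CCC[C@]2(C)[C@@H]1Cc1c(OCOCC[Si](C)(C)C)c(OCOCC[Si](C)(C)C)cc(O[Si](C(C)C)(C(C)C)C(C)C)c1OCOCC[Si](C)(C)C | intermediate
29 | (1S,4aS,8aS)‑1‑{[2,3,6‑tris(SEM‑oxy)‑5‑(triisopropylsilyloxy)phenyl]methyl}‑5,5,8a‑trimethyl‑1,4,4a,5,6,7,8,8a‑octahydronaphthalen‑2‑yl trifluoromethanesulfonate | O=S(=O)(OC1=CC[C@H]2C(C)(C)CCC[C@]2(C)[C@@H]1Cc1c(OCOCC[Si](C)(C)C)c(OCOCC[Si](C)(C)C)cc(O[Si](C(C)C)(C(C)C)C(C)C)c1OCOCC[Si](C)(C)C)C(F)(F)F | intermediate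
30 | triisopropyl[2,4,5‑tris(SEM‑oxy)‑3‑{[(1R,4aS,8aS)‑2,5,5,8a‑tetramethyl‑1,4,4a,5,6,7,8,8a‑octahydronaphthalen‑1‑yl]methyl}phenoxy]silane | CC1=CC[C@H]2C(C)(C)CCC[C@]2(C)[C@@H]1Cc1c(OCOCC[Si](C)(C)C)c(OCOCC[Si](C)(C)C)cc(O[Si](C(C)C)(C(C)C)C(C)C)c1OCOCC[Si](C)(C)C | intermediate
31 | tetrabutylammonium 2,4,5‑tris(SEM‑oxy)‑3‑{[(1R,4aS,8aS)‑2,5,5,8a‑tetramethyl‑1,4,4a,5,6,7,8,8a‑octahydronaphthalen‑1‑yl]methyl}phenoxide | CC1=CC[C@H]2C(C)(C)CCC[C@]2(C)[C@@H]1Cc1c(OCOCC[Si](C)(C)C)c(OCOCC[Si](C)(C)C)cc([O-])c1OCOCC[Si](C)(C)C.CCCC[N+](CCCC)(CCCC)CCCC | intermediate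
32 | tetrabutylammonium 2,4,5‑tris(SEM‑oxy)‑3‑{[(1R,4aS,8aS)‑2,5,5,8a‑tetramethyl‑1,4,4a,5,6,7,8,8a‑octahydronaphthalen‑1‑yl]methyl}phenyl sulfate | CC1=CC[C@H]2C(C)(C)CCC[C@]2(C)[C@@H]1Cc1c(OCOCC[Si](C)(C)C)c(OCOCC[Si](C)(C)C)cc(OS(=O)(=O)[O-])c1OCOCC[Si](C)(C)C.CCCC[N+](CCCC)(CCCC)CCCC | intermediate
33 | tetrabutylammonium 2,4,5‑trihydroxy‑3‑{[(1R,4aS,8aS)‑2,5,5,8a‑tetramethyl‑1,4,4a,5,6,7,8,8a‑octahydronaphthalen‑1‑yl]methyl}phenyl sulfate | CC1=CC[C@H]2C(C)(C)CCC[C@]2(C)[C@@H]1Cc1c(O)c(O)cc(OS(=O)(=O)[O-])c1O.CCCC[N+](CCCC)(CCCC)CCCC | intermediate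
34 | 2,4,5‑trihydroxy‑3‑{[(1R,4aS,8aS)‑2,5,5,8a‑tetramethyl‑1,4,4a,5,6,7,8,8a‑octahydronaphthalen‑1‑yl]methyl}phenyl hydrogen sulfate | CC1=CC[C@H]2C(C)(C)CCC[C@]2(C)[C@@H]1Cc1c(O)c(O)cc(OS(=O)(=O)O)c1O | target

**Step count**
Total step count: 20 (steps 1–7 bicyclic enone, steps 8–15 benzyl bromide, steps 16–20 union and endgame).
Longest linear sequence: 13 steps (14 to 25 by steps 8–15, then steps 16–20); the enone branch gives 12.

**Steps most likely to fail, with fallbacks**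

Step 2 (acid‑initiated ring‑A closure). The strong acid may protonate or cleave the enol acetate before the tertiary cation is trapped, or give Prins‑type by‑products. The fallback sets out from 5 and comes back at 6. Dry HCl in CH2Cl2 at −40 °C adds across the trisubstituted alkene to give the tertiary chloride (S)‑3‑(4‑chloro‑4‑methylpentyl)‑3‑methylcyclohex‑1‑en‑1‑yl acetate F1. SnCl4 in CH2Cl2 at −78 °C then ionises only this chloride under aprotic conditions, and the enol acetate closes ring A by intramolecular tert‑alkylation with loss of acetyl chloride. The same NaOMe equilibration gives 6.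

Step 16 (fragment union). The SN2 reaction joins a neopentylic enolate carbon to a di‑ortho‑substituted, labile benzylic bromide; slow alkylation would allow proton transfer and epimerisation. The fallback sets out from 13 (with 25) and comes back at 27. Condensation of 13 with 1,1‑dimethylhydrazine (cat. AcOH, EtOH, reflux) gives the N,N‑dimethylhydrazone of 13 F2. LiN(i‑Pr)2 deprotonates its α′‑CH2, and the more nucleophilic azaenolate is alkylated by 25 on the same face, anti to the angular methyl, to give the alkylated N,N‑dimethylhydrazone F3. Buffered aqueous CuCl2 in THF at pH 7 cleaves the hydrazone to ketone 27.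

Step 20 (triple SEM cleavage on the sulfate). Three acetal cleavages must go to completion on an oxidation‑prone polyphenol without hydroxymethylation by the released formaldehyde. The fallback sets out from 30 and comes back at 34. Bu4NF at 0 °C gives the isolated tris‑SEM phenol F4. 2,2,2‑Trichloroethyl chlorosulfate (Cl3CCH2OSO2Cl) with Et3N and DMAP converts it into the neutral, chromatographable aryl 2,2,2‑trichloroethyl sulfate diester F5. MgBr2·OEt2 in Et2O/MeNO2 then removes the three SEM groups, which the masked sulfate tolerates, to give the triol trichloroethyl sulfate F6. Zn dust with HCO2NH4 in MeOH cleaves the trichloroethyl group reductively to the ammonium aryl sulfate F7, and H+‑form resin gives 34.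

**Further compounds**
F1 | step 2 | (S)‑3‑(4‑chloro‑4‑methylpentyl)‑3‑methylcyclohex‑1‑en‑1‑yl acetate | CC(=O)OC1=C[C@](C)(CCCC(C)(C)Cl)CCC1
F2 | step 16 | N,N‑dimethylhydrazone of 13 (C=N geometry not controlled) | CN(C)N=C1C=C[C@H]2C(C)(C)CCC[C@]2(C)C1
F3 | step 16 | N,N‑dimethylhydrazone of 27 (C=N geometry not controlled) | CN(C)N=C1C=C[C@H]2C(C)(C)CCC[C@]2(C)[C@@H]1Cc1c(OCOCC[Si](C)(C)C)c(OCOCC[Si](C)(C)C)cc(O[Si](C(C)C)(C(C)C)C(C)C)c1OCOCC[Si](C)(C)C
F4 | step 20 | 2,4,5‑tris(SEM‑oxy)‑3‑{[(1R,4aS,8aS)‑2,5,5,8a‑tetramethyl‑1,4,4a,5,6,7,8,8a‑octahydronaphthalen‑1‑yl]methyl}phenol | CC1=CC[C@H]2C(C)(C)CCC[C@]2(C)[C@@H]1Cc1c(OCOCC[Si](C)(C)C)c(OCOCC[Si](C)(C)C)cc(O)c1OCOCC[Si](C)(C)C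
F5 | step 20 | 2,4,5‑tris(SEM‑oxy)‑3‑{[(1R,4aS,8aS)‑2,5,5,8a‑tetramethyl‑1,4,4a,5,6,7,8,8a‑octahydronaphthalen‑1‑yl]methyl}phenyl 2,2,2‑trichloroethyl sulfate | CC1=CC[C@H]2C(C)(C)CCC[C@]2(C)[C@@H]1Cc1c(OCOCC[Si](C)(C)C)c(OCOCC[Si](C)(C)C)cc(OS(=O)(=O)OCC(Cl)(Cl)Cl)c1OCOCC[Si](C)(C)C
F6 | step 20 | 2,4,5‑trihydroxy‑3‑{[(1R,4aS,8aS)‑2,5,5,8a‑tetramethyl‑1,4,4a,5,6,7,8,8a‑octahydronaphthalen‑1‑yl]methyl}phenyl 2,2,2‑trichloroethyl sulfate | CC1=CC[C@H]2C(C)(C)CCC[C@]2(C)[C@@H]1Cc1c(O)c(O)cc(OS(=O)(=O)OCC(Cl)(Cl)Cl)c1O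
F7 | step 20 | ammonium 2,4,5‑trihydroxy‑3‑{[(1R,4aS,8aS)‑2,5,5,8a‑tetramethyl‑1,4,4a,5,6,7,8,8a‑octahydronaphthalen‑1‑yl]methyl}phenyl sulfate | CC1=CC[C@H]2C(C)(C)CCC[C@]2(C)[C@@H]1Cc1c(O)c(O)cc(OS(=O)(=O)[O-])c1O.[NH4+]
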